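**Retrosynthetic overview**
- The target 24 comes from its 4'-MOM ether 23 by mild acid cleavage (isoflavone numbering throughout: O1, C2–C4, C4a, C5–C8, C8a).
- The strategy rests on ring A: the C7 hydroxyl and the C8 prenyl group are neighbours, C8 sits next to C8a that carries ring oxygen O1, and C6 is already alkylated. Both the C7–O and the C8–CH2 bonds are therefore cut back to a C7–C8 aryne plus 2-methylbut-3-en-2-ol 19; the aryne comes from 8-silyl 7-triflate 18.
- 18 comes from 7-hydroxy-8-silylisoflavone 17, made by Suzuki coupling of 3-iodochromone 15 with boronic acid 16.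
- 15 comes from acetophenone 13 through an enaminone; 13 comes from resorcinol by three successive directed ortho-metalations (silicon, prenyl, acetyl).
- Ring order: ring A is resorcinol, the pyranone ring C is closed in step 7, ring B is attached in step 8.

Key step: step 10

Assumption: the target is 7,4'-dihydroxy-6,8-diprenylisoflavone with no stereocentre, and compounds 5, 9, 16 and 19 are taken as purchased.

**Step 1**
Reactants: 1 resorcinol
Product: 2 1,3-bis(methoxymethoxy)benzene
Conditions: NaH, MOMCl, DMF, 0 °C to rt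
Reagents that add atoms: chloromethyl methyl ether, COCCl
Why: Double Williamson etherification of the two phenoxides should install the MOM groups that direct all three later metalations.

**Step 2**
Reactants: 2 1,3-bis(methoxymethoxy)benzene
Product: 4 [2,6-bis(methoxymethoxy)phenyl]trimethylsilane, via 2,6-bis(methoxymethoxy)phenyllithium 3 (not isolated)
Conditions: n-BuLi, THF, 0 °C to rt; TMSCl, −78 °C to rt
Reagents that add atoms: chlorotrimethylsilane, C[Si](C)(C)Cl
Why: Directed ortho-metalation should occur at the position flanked and chelated by both OMOM groups, and the aryllithium is then silylated.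

**Step 3**
Reactants: 4 [2,6-bis(methoxymethoxy)phenyl]trimethylsilane; 5 prenyl bromide (1-bromo-3-methylbut-2-ene)
Product: 8 [2,6-bis(methoxymethoxy)-3-(3-methylbut-2-en-1-yl)phenyl]trimethylsilane, via aryllithium 6 (not isolated), via arylcopper 7 (not isolated)
Conditions: s-BuLi, TMEDA, THF, −78 to −20 °C; CuBr·SMe2, −78 °C; 5, −78 °C to rt
Reagents that add atoms: none
Why: With the position between the oxygens blocked by silicon, the second directed ortho-metalation can only go next to one OMOM group, and the arylcopper should couple with the primary allylic bromide at its CH2 carbon (SN2 allylation) to give the linear prenyl group.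

**Step 4**
Reactants: 8 [2,6-bis(methoxymethoxy)-3-(3-methylbut-2-en-1-yl)phenyl]trimethylsilane; 9 N-methoxy-N-methylacetamide
Product: 11 1-[2,4-bis(methoxymethoxy)-5-(3-methylbut-2-en-1-yl)-3-(trimethylsilyl)phenyl]ethan-1-one, via aryllithium 10 (not isolated)
Conditions: s-BuLi, TMEDA, THF, −78 °C; 9, −78 to 0 °C; aq. NH4Cl
Reagents that add atoms: none
Why: The third directed ortho-metalation, run cold so that OMOM-complexed ring deprotonation outruns removal of a benzylic-allylic proton, lithiates the last position next to an OMOM group, and the Weinreb amide acylation should stop at the ketone stage.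

**Step 5**
Reactants: 11 1-[2,4-bis(methoxymethoxy)-5-(3-methylbut-2-en-1-yl)-3-(trimethylsilyl)phenyl]ethan-1-one
Product: 13 1-[2,4-dihydroxy-5-(3-methylbut-2-en-1-yl)-3-(trimethylsilyl)phenyl]ethan-1-one, via bis(trimethylsilyl) ether 12 (not isolated)
Conditions: TMSOTf, 2,2′-bipyridyl, MeCN, 0 °C to rt; then H2O
Reagents that add atoms: none
Why: Silyl triflate with 2,2′-bipyridyl should turn aryl MOM ethers into aryl silyl ethers by transfer of the methoxymethyl group to nitrogen (a buffered, non-protic MOM cleavage), and these hydrolyse on aqueous work-up, so neither ipso-protodesilylation at the C–SiMe3 carbon nor acid cyclisation of the prenyl group is expected.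

**Step 6**
Reactants: 13 1-[2,4-dihydroxy-5-(3-methylbut-2-en-1-yl)-3-(trimethylsilyl)phenyl]ethan-1-one
Product: 14 (E)-3-(dimethylamino)-1-[2,4-dihydroxy-5-(3-methylbut-2-en-1-yl)-3-(trimethylsilyl)phenyl]prop-2-en-1-one
Conditions: t-BuOCH(NMe2)2, PhMe, 60 °C
Reagents that add atoms: tert-butoxybis(dimethylamino)methane, CC(C)(C)OC(N(C)C)N(C)C
Why: Condensation of the methyl ketone with the aminal ester (enaminone formation) should give the hydrogen-bonded E-enaminone as the thermodynamic isomer, and this reagent has no O-methyl group that could alkylate the free phenols.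

**Step 7**
Reactants: 14 (E)-3-(dimethylamino)-1-[2,4-dihydroxy-5-(3-methylbut-2-en-1-yl)-3-(trimethylsilyl)phenyl]prop-2-en-1-one
Product: 15 7-hydroxy-3-iodo-6-(3-methylbut-2-en-1-yl)-8-(trimethylsilyl)-4H-chromen-4-one
Conditions: I2 (1.05 equiv), CHCl3, 0 °C to rt
Reagents that add atoms: iodine, II
Why: Iodination at the enaminone α-carbon, attack of the ortho-hydroxyl on the iminium carbon and loss of dimethylamine (iodocyclisation to a 3-iodochromone) close pyranone ring C; the enaminone is far more nucleophilic than the prenyl alkene or the aryl silane, so one equivalent of iodine should be consumed there.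

**Step 8**
Reactants: 15 7-hydroxy-3-iodo-6-(3-methylbut-2-en-1-yl)-8-(trimethylsilyl)-4H-chromen-4-one; 16 4-(methoxymethoxy)phenylboronic acid
Product: 17 7-hydroxy-3-[4-(methoxymethoxy)phenyl]-6-(3-methylbut-2-en-1-yl)-8-(trimethylsilyl)-4H-chromen-4-one
Conditions: Pd(PPh3)4 (5 mol%), Na2CO3, DME/H2O, 80 °C
Reagents that add atoms: none
Why: Suzuki–Miyaura coupling at the reactive C3–I bond should attach ring B, and the 7-hydroxyl, present as its phenoxide, lowers the sensitivity of the pyranone to aqueous base.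

**Step 9**
Reactants: 17 7-hydroxy-3-[4-(methoxymethoxy)phenyl]-6-(3-methylbut-2-en-1-yl)-8-(trimethylsilyl)-4H-chromen-4-one
Product: 18 3-[4-(methoxymethoxy)phenyl]-6-(3-methylbut-2-en-1-yl)-4-oxo-8-(trimethylsilyl)-4H-chromen-7-yl trifluoromethanesulfonate
Conditions: Tf2O, pyridine, CH2Cl2, −78 to 0 °C
Reagents that add atoms: trifluoromethanesulfonic anhydride, O=S(=O)(OS(=O)(=O)C(F)(F)F)C(F)(F)F
Why: O-Sulfonylation of the only free phenol should give the ortho-silyl aryl triflate, the standard fluoride-triggered aryne precursor.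

**Step 10**
Reactants: 18 3-[4-(methoxymethoxy)phenyl]-6-(3-methylbut-2-en-1-yl)-4-oxo-8-(trimethylsilyl)-4H-chromen-7-yl trifluoromethanesulfonate; 19 2-methylbut-3-en-2-ol
Product: 23 7-hydroxy-3-[4-(methoxymethoxy)phenyl]-6,8-bis(3-methylbut-2-en-1-yl)-4H-chromen-4-one, via 7,8-didehydroisoflavone aryne 20 (not isolated), via aryl 1,1-dimethylallyl ether 21 (not isolated), via cyclohexadienone 22 (not isolated)
Conditions: CsF (3 equiv), 19 (20 equiv), MeCN, 0 °C to rt; then PhMe, 100 °C
Reagents that add atoms: none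
Why: Proposed new method: fluoride attacks the C8 silicon and triflate leaves from C7 to give aryne 20, whose C7 end is the more electrophilic because the σ-withdrawing C8a–O1 bond next to C8 widens the angle at C7 and stabilises charge building at C8; the hydroxyl oxygen of 19 should therefore add at C7 and the C8 carbanion is protonated to give ether 21 (direct closure of the carbanion on the vinyl terminus, as in the aryne aza-Claisen reaction, would give the same skeleton). On warming, 21 should undergo an aromatic Claisen [3,3] shift through a chair-like six-membered transition state that forms C8–CH2 and transposes the allyl unit to the linear prenyl group, and dienone 22 tautomerises to phenol 23. The closest known reactions are aryne O-arylation of alcohols, the aryne aza-Claisen reaction of tertiary allylamines and the thermal Claisen rearrangement of aryl 1,1-dimethylallyl ethers; new here are the hindered tertiary allylic alcohol on a chromone aryne and the coupling of both events in one flask. No ring is closed and no stereocentre remains, since the sp3 C8 of 22 is lost on enolisation. The step needs attack at C7 rather than C8 (secured by the ring oxygen on C8a, which the C6 alkyl group should not override), migration only to C8 (C6 and C4a are substituted) and survival of the pyranone C2 (the neutral tertiary alcohol is a poor conjugate donor). Holding the first stage cold until 18 is consumed keeps the phenoxide of 23 from meeting unreacted aryne.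

**Step 11**
Reactants: 23 7-hydroxy-3-[4-(methoxymethoxy)phenyl]-6,8-bis(3-methylbut-2-en-1-yl)-4H-chromen-4-one
Product: 24 7-hydroxy-3-(4-hydroxyphenyl)-6,8-bis(3-methylbut-2-en-1-yl)-4H-chromen-4-one
Conditions: HCl (2 M aq.), MeOH, 40 °C
Reagents that add atoms: none
Why: Acid-catalysed acetal exchange with methanol should cleave the aryl MOM ether under conditions mild enough to leave the two ortho-prenyl groups uncyclised.

**Compound list**
1 | resorcinol | Oc1cccc(O)c1 | starting material
2 | 1,3-bis(methoxymethoxy)benzene | COCOc1cccc(OCOC)c1 | intermediate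
3 | 2,6-bis(methoxymethoxy)phenyllithium | [Li]c1c(OCOC)cccc1OCOC | intermediate
4 | [2,6-bis(methoxymethoxy)phenyl]trimethylsilane | COCOc1cccc(OCOC)c1[Si](C)(C)C | intermediate
5 | prenyl bromide (1-bromo-3-methylbut-2-ene) | CC(C)=CCBr | starting material
6 | 2,4-bis(methoxymethoxy)-3-(trimethylsilyl)phenyllithium | [Li]c1ccc(OCOC)c([Si](C)(C)C)c1OCOC | intermediate
7 | 2,4-bis(methoxymethoxy)-3-(trimethylsilyl)phenylcopper | [Cu]c1ccc(OCOC)c([Si](C)(C)C)c1OCOC | intermediate
8 | [2,6-bis(methoxymethoxy)-3-(3-methylbut-2-en-1-yl)phenyl]trimethylsilane | CC(C)=CCc1ccc(OCOC)c([Si](C)(C)C)c1OCOC | intermediate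
9 | N-methoxy-N-methylacetamide | CC(=O)N(C)OC | starting material
10 | 2,4-bis(methoxymethoxy)-5-(3-methylbut-2-en-1-yl)-3-(trimethylsilyl)phenyllithium | CC(C)=CCc1cc([Li])c(OCOC)c([Si](C)(C)C)c1OCOC | intermediate
11 | 1-[2,4-bis(methoxymethoxy)-5-(3-methylbut-2-en-1-yl)-3-(trimethylsilyl)phenyl]ethan-1-one | CC(=O)c1cc(CC=C(C)C)c(OCOC)c([Si](C)(C)C)c1OCOC | intermediate
12 | 1-[5-(3-methylbut-2-en-1-yl)-3-(trimethylsilyl)-2,4-bis(trimethylsilyloxy)phenyl]ethan-1-one | CC(=O)c1cc(CC=C(C)C)c(O[Si](C)(C)C)c([Si](C)(C)C)c1O[Si](C)(C)C | intermediate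
13 | 1-[2,4-dihydroxy-5-(3-methylbut-2-en-1-yl)-3-(trimethylsilyl)phenyl]ethan-1-one | CC(=O)c1cc(CC=C(C)C)c(O)c([Si](C)(C)C)c1O | intermediate
14 | (E)-3-(dimethylamino)-1-[2,4-dihydroxy-5-(3-methylbut-2-en-1-yl)-3-(trimethylsilyl)phenyl]prop-2-en-1-one | CN(C)/C=C/C(=O)c1cc(CC=C(C)C)c(O)c([Si](C)(C)C)c1O | intermediate
15 | 7-hydroxy-3-iodo-6-(3-methylbut-2-en-1-yl)-8-(trimethylsilyl)-4H-chromen-4-one | O=c1c(I)coc2c([Si](C)(C)C)c(O)c(CC=C(C)C)cc12 | intermediate
16 | 4-(methoxymethoxy)phenylboronic acid | COCOc1ccc(B(O)O)cc1 | starting material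
17 | 7-hydroxy-3-[4-(methoxymethoxy)phenyl]-6-(3-methylbut-2-en-1-yl)-8-(trimethylsilyl)-4H-chromen-4-one | O=c1c(-c2ccc(OCOC)cc2)coc2c([Si](C)(C)C)c(O)c(CC=C(C)C)cc12 | intermediate
18 | 3-[4-(methoxymethoxy)phenyl]-6-(3-methylbut-2-en-1-yl)-4-oxo-8-(trimethylsilyl)-4H-chromen-7-yl trifluoromethanesulfonate | O=c1c(-c2ccc(OCOC)cc2)coc2c([Si](C)(C)C)c(OS(=O)(=O)C(F)(F)F)c(CC=C(C)C)cc12 | intermediate
19 | 2-methylbut-3-en-2-ol | CC(C)(O)C=C | starting material
20 | 7,8-didehydro-3-[4-(methoxymethoxy)phenyl]-6-(3-methylbut-2-en-1-yl)-4H-chromen-4-one (aryne) | O=C1C(c2ccc(OCOC)cc2)=COC2=C1C=C(CC=C(C)C)C#C2 | intermediate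
21 | 3-[4-(methoxymethoxy)phenyl]-7-[(2-methylbut-3-en-2-yl)oxy]-6-(3-methylbut-2-en-1-yl)-4H-chromen-4-one | O=c1c(-c2ccc(OCOC)cc2)coc2cc(OC(C)(C)C=C)c(CC=C(C)C)cc12 | intermediate
22 | 3-[4-(methoxymethoxy)phenyl]-6,8-bis(3-methylbut-2-en-1-yl)-8H-chromene-4,7-dione (racemic at C8, transient) | O=C1C(c2ccc(OCOC)cc2)=COC2=C1C=C(CC=C(C)C)C(=O)C2CC=C(C)C | intermediate
23 | 7-hydroxy-3-[4-(methoxymethoxy)phenyl]-6,8-bis(3-methylbut-2-en-1-yl)-4H-chromen-4-one | CC(C)=CCc1cc2c(=O)c(-c3ccc(OCOC)cc3)coc2c(CC=C(C)C)c1O | intermediate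
24 | 7-hydroxy-3-(4-hydroxyphenyl)-6,8-bis(3-methylbut-2-en-1-yl)-4H-chromen-4-one | CC(C)=CCc1cc2c(=O)c(-c3ccc(O)cc3)coc2c(CC=C(C)C)c1O | target

**Step count**
Total steps: 11. Longest linear sequence: 11 steps, from resorcinol 1 to target 24.

**Steps most likely to fail**

1. Step 10. The hindered tertiary alcohol may add too slowly, so that the aryne is consumed by fluoride, by an ene-type reaction with the neighbouring C6 prenyl group or by self-reaction. The oxygen may also enter at C8, or the ether may not rearrange cleanly in the basic mixture.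
Fallback with known reactions, setting out from triflate 18 and returning at 23:
   - The aryne would be trapped by O–H insertion of a carboxylic acid (CsF, AcOH, MeCN, rt) to give 7-acetoxy-3-[4-(methoxymethoxy)phenyl]-6-(3-methylbut-2-en-1-yl)-4H-chromen-4-one F1.
   - Methanolysis (K2CO3, MeOH, 0 °C) would give 7-hydroxy-3-[4-(methoxymethoxy)phenyl]-6-(3-methylbut-2-en-1-yl)-4H-chromen-4-one F2.
   - Copper-catalysed O-alkylation with 2-methylbut-3-yn-2-yl trifluoroacetate (CuCl2, DBU, MeCN, 0 °C) would give 3-[4-(methoxymethoxy)phenyl]-7-[(2-methylbut-3-yn-2-yl)oxy]-6-(3-methylbut-2-en-1-yl)-4H-chromen-4-one F3.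
   - Semihydrogenation (H2, Pd/CaCO3 poisoned with Pb(OAc)2, quinoline, EtOAc) would give ether 21, now isolated, and heating (PhMe, 110 °C) would effect the Claisen rearrangement to 23.

2. Step 7. Iodine may be drawn to the electron-rich ring carrying the free para-hydroxyl, leading to iodoetherification of the prenyl alkene onto that oxygen or ipso-iododesilylation.
Fallback, setting out from acetophenone 13 and returning at 18, so that step 9 is no longer needed:
   - The non-chelated hydroxyl would be triflated first (Tf2O 1.0 equiv, pyridine, CH2Cl2, −78 °C) to give 4-acetyl-3-hydroxy-6-(3-methylbut-2-en-1-yl)-2-(trimethylsilyl)phenyl trifluoromethanesulfonate F4, which masks the phenol and deactivates the ring.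
   - Condensation with t-BuOCH(NMe2)2 (PhMe, 60 °C) would give (E)-4-[3-(dimethylamino)prop-2-enoyl]-3-hydroxy-6-(3-methylbut-2-en-1-yl)-2-(trimethylsilyl)phenyl trifluoromethanesulfonate F5.
   - Iodocyclisation (I2, CHCl3) would give 3-iodo-6-(3-methylbut-2-en-1-yl)-4-oxo-8-(trimethylsilyl)-4H-chromen-7-yl trifluoromethanesulfonate F6.
   - Fluoride-free Suzuki coupling with 16 (Pd(PPh3)4, Na2CO3, DME/H2O, 60 °C) at the C3–I bond, which is far more reactive than the doubly flanked triflate, would give 18.

3. Step 4. The base may remove a benzylic-allylic proton of the prenyl group instead of the ring proton, or the aryllithium may take a proton from the acetyl group of 9 instead of adding.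
Fallback, setting out from silane 4 (so that step 3 is replaced as well) and returning at 11, with the prenyl group introduced last as an electrophile:
   - Lithiation and formylation (s-BuLi, TMEDA, THF, −78 °C; DMF) would give 2,4-bis(methoxymethoxy)-3-(trimethylsilyl)benzaldehyde F7.
   - The formyl group would be masked in situ with lithium N-methylpiperazide, a weak director, so that OMOM-directed lithiation goes to the position next to the other OMOM group (s-BuLi, TMEDA, −40 °C). Coupling with 5 via CuBr·SMe2 and aqueous work-up would give 2,4-bis(methoxymethoxy)-5-(3-methylbut-2-en-1-yl)-3-(trimethylsilyl)benzaldehyde F8.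
   - Addition of MeMgBr (THF, 0 °C) would give racemic 1-[2,4-bis(methoxymethoxy)-5-(3-methylbut-2-en-1-yl)-3-(trimethylsilyl)phenyl]ethan-1-ol F9, and Dess–Martin oxidation (CH2Cl2, NaHCO3) would give 11.

**Further compounds**
F1 | step 10 | 7-acetoxy-3-[4-(methoxymethoxy)phenyl]-6-(3-methylbut-2-en-1-yl)-4H-chromen-4-one | CC(=O)Oc1cc2occ(-c3ccc(OCOC)cc3)c(=O)c2cc1CC=C(C)C
F2 | step 10 | 7-hydroxy-3-[4-(methoxymethoxy)phenyl]-6-(3-methylbut-2-en-1-yl)-4H-chromen-4-one | Oc1cc2occ(-c3ccc(OCOC)cc3)c(=O)c2cc1CC=C(C)C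
F3 | step 10 | 3-[4-(methoxymethoxy)phenyl]-7-[(2-methylbut-3-yn-2-yl)oxy]-6-(3-methylbut-2-en-1-yl)-4H-chromen-4-one | C#CC(C)(C)Oc1cc2occ(-c3ccc(OCOC)cc3)c(=O)c2cc1CC=C(C)C
F4 | step 7 | 4-acetyl-3-hydroxy-6-(3-methylbut-2-en-1-yl)-2-(trimethylsilyl)phenyl trifluoromethanesulfonate | CC(=O)c1cc(CC=C(C)C)c(OS(=O)(=O)C(F)(F)F)c([Si](C)(C)C)c1O
F5 | step 7 | (E)-4-[3-(dimethylamino)prop-2-enoyl]-3-hydroxy-6-(3-methylbut-2-en-1-yl)-2-(trimethylsilyl)phenyl trifluoromethanesulfonate | CN(C)/C=C/C(=O)c1cc(CC=C(C)C)c(OS(=O)(=O)C(F)(F)F)c([Si](C)(C)C)c1O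
F6 | step 7 | 3-iodo-6-(3-methylbut-2-en-1-yl)-4-oxo-8-(trimethylsilyl)-4H-chromen-7-yl trifluoromethanesulfonate | O=c1c(I)coc2c([Si](C)(C)C)c(OS(=O)(=O)C(F)(F)F)c(CC=C(C)C)cc12
F7 | step 4 | 2,4-bis(methoxymethoxy)-3-(trimethylsilyl)benzaldehyde | O=Cc1ccc(OCOC)c([Si](C)(C)C)c1OCOC
F8 | step 4 | 2,4-bis(methoxymethoxy)-5-(3-methylbut-2-en-1-yl)-3-(trimethylsilyl)benzaldehyde | O=Cc1cc(CC=C(C)C)c(OCOC)c([Si](C)(C)C)c1OCOC
F9 | step 4 | 1-[2,4-bis(methoxymethoxy)-5-(3-methylbut-2-en-1-yl)-3-(trimethylsilyl)phenyl]ethan-1-ol (racemic) | CC(O)c1cc(CC=C(C)C)c(OCOC)c([Si](C)(C)C)c1OCOC
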